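**Retrosynthetic overview**
1. The target comes from acid unmasking of a C1' dimethyl ketal and a 13‑O‑silyl ether, preceded by face‑selective reduction of the C4' ketone and catalyst‑controlled nucleophilic epoxidation of a 2‑alkyl quinone monoketal (oxirane formed last).
2. Key C11–C5' bond: Pd‑mediated union of a drimenylzinc iodide with a 2‑iodo quinone monoketal. C5', natively the enolate carbon of the C4' ketone, is used with reversed polarity as an α‑keto cation (enolonium‑type a2) acceptor, so no arene‑level coupling or late dearomatisation is needed.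
3. The drimane half comes from C3 deoxygenation and C11 OAc→I exchange of the product of an SnCl4‑promoted, epoxide‑initiated bicyclisation of a (10S,11S)‑epoxy‑12‑silyloxyfarnesyl acetate, itself from SeO2 oxidation and Sharpless epoxidation of (E,E)‑farnesyl acetate.
4. The oxygenated six‑membered ring is brought in preformed from 4‑methoxy‑3‑methylphenol (iodination, oxidative dearomatisation).
5. Ring order: ring A then ring B in one cascade, the carbocycle C1'–C6' imported intact, oxirane last.

Assumption: drimane locants are used for the decalin (C11 = CH2 on C9, C12 = CH3 on C8, C13 = oxygenated 4α‑CH2, C14 = 4β‑CH3, C15 = 10β‑CH3), farnesane locants for open‑chain compounds, and primed locants for the oxygenated ring (C1' = final ketone carbon, C2' = C‑methyl carbon, C4' = carbinol, C5' = quaternary oxirane carbon bearing C11, C6' = oxirane CH); TBS = tert‑butyldimethylsilyl.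

**Route**

Step 1
Reactants: 1 (2E,6E)-farnesyl acetate
Product: 2 (2E,6E,10E)-12-hydroxyfarnesyl acetate
Conditions: SeO2 (10 mol %), t-BuOOH, salicylic acid (cat.), CH2Cl2, 0 °C → rt
Reagents that add atoms: tert-butyl hydroperoxide, CC(C)(C)OO
Why: Riley (SeO2) allylic oxidation by ene reaction/[2,3]-shift attacks the most electron-rich, least hindered terminal olefin and oxidises only its E-methyl group, giving the (10E)-allylic alcohol whose geometry later fixes C4.

Step 2
Reactants: 2 (2E,6E,10E)-12-hydroxyfarnesyl acetate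
Product: 3 (2E,6E,10S,11S)-10,11-epoxy-12-hydroxyfarnesyl acetate
Conditions: Ti(OiPr)4 (10 mol %), L-(+)-diethyl tartrate (12 mol %), t-BuOOH, 4 Å MS, CH2Cl2, −20 °C
Reagents that add atoms: tert-butyl hydroperoxide, CC(C)(C)OO
Why: Sharpless asymmetric epoxidation touches only the free allylic alcohol and, with L-(+)-DET, delivers oxygen to the face that gives the (10S,11S)-epoxide (the same face that gives 2S,3S from geraniol), which is the stereo-controller of the whole decalin.

Step 3
Reactants: 3 (2E,6E,10S,11S)-10,11-epoxy-12-hydroxyfarnesyl acetate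
Product: 4 (2E,6E,10S,11S)-12-(tert-butyldimethylsilyloxy)-10,11-epoxyfarnesyl acetate
Conditions: TBSCl, imidazole, CH2Cl2, 0 °C → rt
Reagents that add atoms: tert-butyldimethylsilyl chloride, CC(C)(C)[Si](C)(C)Cl
Why: Standard silylation of the primary alcohol gives a weakly Lewis-basic ether that survives the later Lewis acid, radical, organozinc, peroxide and hydride steps and is removed by HF at the end.

Step 4
Reactants: 4 (2E,6E,10S,11S)-12-(tert-butyldimethylsilyloxy)-10,11-epoxyfarnesyl acetate
Product: 5 3β-hydroxy-13-(tert-butyldimethylsilyloxy)drim-7-en-11-yl acetate (3S; 4α-CH2OTBS; 4β-CH3; 5α-H; 9α-H; 10β-CH3)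
Conditions: SnCl4 (1.1 equiv), CH2Cl2 (0.01 M), −78 °C; then H2O; AgNO3–silica chromatography
Reagents that add atoms: none
Why: Epoxide-initiated cationic polyene cyclisation (Stork–Eschenmoser chair–chair cascade) in which the 6,7-olefin opens the activated oxirane at tertiary C11 with inversion so that the former E-CH2OTBS becomes 4α (equatorial) and CH3 4β, the retained 10S carbinol (3β-OH, equatorial) dictates the absolute fold giving 5α-H/10β-CH3, the E-2,3-olefin gives 9α-H with equatorial CH2OAc, and loss of H-7 from the C8 cation gives the Δ7 olefin (the exocyclic isomer is removed on AgNO3–silica).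

Step 5
Reactants: 5 3β-hydroxy-13-(tert-butyldimethylsilyloxy)drim-7-en-11-yl acetate
Product: 6 3β-(imidazol-1-ylthiocarbonyloxy)-13-(tert-butyldimethylsilyloxy)drim-7-en-11-yl acetate
Conditions: 1,1'-thiocarbonyldiimidazole, DMAP (cat.), toluene, 90 °C
Reagents that add atoms: 1,1'-thiocarbonyldiimidazole, S=C(n1ccnc1)n1ccnc1
Why: Acylation of the only free hydroxyl with thiocarbonyldiimidazole gives the Barton–McCombie precursor without affecting acetate, silyl ether or olefin.

Step 6
Reactants: 6 3β-(imidazol-1-ylthiocarbonyloxy)-13-(tert-butyldimethylsilyloxy)drim-7-en-11-yl acetate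
Product: 7 13-(tert-butyldimethylsilyloxy)drim-7-en-11-yl acetate
Conditions: Bu3SnH, AIBN (cat.), toluene, 110 °C
Reagents that add atoms: none
Why: Barton–McCombie radical deoxygenation, in which Bu3Sn• adds to C=S and β-scission gives the secondary C3 radical that abstracts H from Bu3SnH, removes the now superfluous controller stereocenter without touching C4.

Step 7
Reactants: 7 13-(tert-butyldimethylsilyloxy)drim-7-en-11-yl acetate
Product: 8 13-(tert-butyldimethylsilyloxy)drim-7-en-11-ol
Conditions: K2CO3 (cat.), MeOH, rt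
Reagents that add atoms: none
Why: Base-catalysed transesterification (Zemplén-type methanolysis) frees the C11 alcohol while the hindered neopentyl silyl ether is stable.

Step 8
Reactants: 8 13-(tert-butyldimethylsilyloxy)drim-7-en-11-ol
Product: 9 11-iodo-13-(tert-butyldimethylsilyloxy)drim-7-ene
Conditions: I2, PPh3, imidazole, toluene, 60 °C
Reagents that add atoms: iodine, II
Why: Appel-type (Garegg–Samuelsson) iodination proceeds by SN2 displacement of the alkoxyphosphonium by iodide at primary C11, with no stereocenter involved.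

Step 9
Reactants: 10 4-methoxy-3-methylphenol
Product: 11 2-iodo-4-methoxy-5-methylphenol
Conditions: N-iodosuccinimide, TsOH·H2O (10 mol %), MeCN, 0 °C → rt
Reagents that add atoms: N-iodosuccinimide, O=C1CCC(=O)N1I
Why: Electrophilic aromatic iodination occurs ortho to the strongly activating OH at the unhindered C6 (para to CH3) and not at the position flanked by OH and CH3.

Step 10
Reactants: 11 2-iodo-4-methoxy-5-methylphenol
Product: 12 2-iodo-4,4-dimethoxy-5-methylcyclohexa-2,5-dien-1-one
Conditions: PhI(OAc)2, MeOH, 0 °C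
Reagents that add atoms: methanol, CO
Why: Oxidative dearomatisation with an iodine(III) reagent generates a phenoxenium-type intermediate that methanol traps at the methoxy-bearing para carbon, giving the quinone monoketal with the C–I bond intact.

Step 11
Reactants: 9 11-iodo-13-(tert-butyldimethylsilyloxy)drim-7-ene; 12 2-iodo-4,4-dimethoxy-5-methylcyclohexa-2,5-dien-1-one
Product: 14 2-[13-(tert-butyldimethylsilyloxy)drim-7-en-11-yl]-4,4-dimethoxy-5-methylcyclohexa-2,5-dien-1-one, via drimenylzinc iodide 13 (not isolated)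
Conditions: 9, Zn dust (activated with TMSCl/BrCH2CH2Br), LiCl, THF, 45 °C; decant from excess Zn; then 12, Pd2(dba)3 (2.5 mol %), SPhos (10 mol %), THF/NMP, rt
Reagents that add atoms: none
Why: Negishi cross-coupling after direct zinc insertion, in which C5', the natural enolate (donor) carbon of the C4' ketone, is offered as its α-iodo enone (an α-keto vinyl cation, enolonium-type a2 acceptor) and joined to the donor C11 of the alkylzinc so that two natively nucleophilic carbons are united at the quinone-monoketal oxidation level; Pd(0) inserts only into the C(sp2)–I bond, the bulky biarylphosphine outruns β-hydride elimination, and no stereocenter is created or disturbed.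

Step 12
Reactants: 14 2-[13-(tert-butyldimethylsilyloxy)drim-7-en-11-yl]-4,4-dimethoxy-5-methylcyclohexa-2,5-dien-1-one
Product: 15 (5'R,6'S)-5',6'-epoxy-5'-[13-(tert-butyldimethylsilyloxy)drim-7-en-11-yl]-1',1'-dimethoxy-2'-methylcyclohex-2'-en-4'-one
Conditions: t-BuOOH (70 % aq.), N-benzylcinchoninium or N-benzylcinchonidinium chloride (10 mol %, the pseudo-enantiomer giving 5'R,6'S), 1 M NaOH, toluene, 0 °C
Reagents that add atoms: tert-butyl hydroperoxide, CC(C)(C)OO
Why: Weitz–Scheffer nucleophilic epoxidation under Wynberg-type chiral phase-transfer catalysis adds tert-butylperoxide to the unsubstituted β-carbon C6' of the enone (the other β-carbon carries CH3 and the Δ7 olefin is inert to a nucleophilic oxidant), and the cinchona-derived ion pair rather than the remote drimane selects the dienone face to give the (5'R,6'S)-oxirane.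

Step 13
Reactants: 15 (5'R,6'S)-epoxy ketone ketal
Product: 16 (4'R,5'S,6'S)-5',6'-epoxy-5'-[13-(tert-butyldimethylsilyloxy)drim-7-en-11-yl]-1',1'-dimethoxy-2'-methylcyclohex-2'-en-4'-ol
Conditions: DIBAL-H, THF, −78 °C; Rochelle salt work-up
Reagents that add atoms: none
Why: Diastereoselective 1,2-reduction in which hydride reaches the C4' carbonyl from the face of the oxirane oxygen (aluminium precoordination to it, the opposite face being shielded by the bulky C5'–CH2-drimenyl group) gives the 4'R alcohol trans to the oxirane.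

Step 14
Reactants: 16 (4'R,5'S,6'S)-epoxy alcohol ketal
Product: 17 epoxypholamin B
Conditions: 48 % aq. HF, MeCN, 0 °C → rt
Reagents that add atoms: water, O
Why: Acid-catalysed ketal hydrolysis unmasks the C1' enone and HF cleaves the silyl ether in the same pot under conditions used for epoxyquinol ketals without opening the oxirane, and no stereocenter is affected.

**Compound list**
1 | (2E,6E)-farnesyl acetate | CC(=O)OC/C=C(\C)CC/C=C(\C)CCC=C(C)C | starting material
2 | (2E,6E,10E)-12-hydroxyfarnesyl acetate | CC(=O)OC/C=C(\C)CC/C=C(\C)CC/C=C(\C)CO | intermediate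
3 | (2E,6E,10S,11S)-10,11-epoxy-12-hydroxyfarnesyl acetate | CC(=O)OC/C=C(\C)CC/C=C(\C)CC[C@@H]1O[C@@]1(C)CO | intermediate
4 | (2E,6E,10S,11S)-12-(tert-butyldimethylsilyloxy)-10,11-epoxyfarnesyl acetate | CC(=O)OC/C=C(\C)CC/C=C(\C)CC[C@@H]1O[C@@]1(C)CO[Si](C)(C)C(C)(C)C | intermediate
5 | 3β-hydroxy-13-(tert-butyldimethylsilyloxy)drim-7-en-11-yl acetate (3S; 4α-CH2OTBS, 4β-CH3, 5α-H, 9α-H, 10β-CH3) | CC(=O)OC[C@H]1C(C)=CC[C@H]2[C@](C)(CO[Si](C)(C)C(C)(C)C)[C@@H](O)CC[C@]12C | intermediate
6 | 3β-(imidazol-1-ylthiocarbonyloxy)-13-(tert-butyldimethylsilyloxy)drim-7-en-11-yl acetate | CC(=O)OC[C@H]1C(C)=CC[C@H]2[C@](C)(CO[Si](C)(C)C(C)(C)C)[C@@H](OC(=S)n3ccnc3)CC[C@]12C | intermediate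
7 | 13-(tert-butyldimethylsilyloxy)drim-7-en-11-yl acetate (4α-CH2OTBS, 5α-H, 9α-H, 10β-CH3) | CC(=O)OC[C@H]1C(C)=CC[C@H]2[C@](C)(CO[Si](C)(C)C(C)(C)C)CCC[C@]12C | intermediate
8 | 13-(tert-butyldimethylsilyloxy)drim-7-en-11-ol | OC[C@H]1C(C)=CC[C@H]2[C@](C)(CO[Si](C)(C)C(C)(C)C)CCC[C@]12C | intermediate
9 | 11-iodo-13-(tert-butyldimethylsilyloxy)drim-7-ene | IC[C@H]1C(C)=CC[C@H]2[C@](C)(CO[Si](C)(C)C(C)(C)C)CCC[C@]12C | intermediate
10 | 4-methoxy-3-methylphenol | COc1ccc(O)cc1C | starting material
11 | 2-iodo-4-methoxy-5-methylphenol | COc1cc(I)c(O)cc1C | intermediate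
12 | 2-iodo-4,4-dimethoxy-5-methylcyclohexa-2,5-dien-1-one | COC1(OC)C=C(I)C(=O)C=C1C | intermediate
13 | [13-(tert-butyldimethylsilyloxy)drim-7-en-11-yl]zinc iodide (not isolated) | I[Zn]C[C@H]1C(C)=CC[C@H]2[C@](C)(CO[Si](C)(C)C(C)(C)C)CCC[C@]12C | intermediate
14 | 2-[13-(tert-butyldimethylsilyloxy)drim-7-en-11-yl]-4,4-dimethoxy-5-methylcyclohexa-2,5-dien-1-one | COC1(OC)C=C(C[C@H]2C(C)=CC[C@H]3[C@](C)(CO[Si](C)(C)C(C)(C)C)CCC[C@]23C)C(=O)C=C1C | intermediate
15 | (5'R,6'S)-5',6'-epoxy-5'-[13-(tert-butyldimethylsilyloxy)drim-7-en-11-yl]-1',1'-dimethoxy-2'-methylcyclohex-2'-en-4'-one | CC1=CC(=O)[C@]2(C[C@H]3C(C)=CC[C@H]4[C@](C)(CO[Si](C)(C)C(C)(C)C)CCC[C@]34C)O[C@@H]2C1(OC)OC | intermediate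
16 | (4'R,5'S,6'S)-5',6'-epoxy-5'-[13-(tert-butyldimethylsilyloxy)drim-7-en-11-yl]-1',1'-dimethoxy-2'-methylcyclohex-2'-en-4'-ol (OH trans to oxirane O) | CC1=C[C@@H](O)[C@]2(C[C@H]3C(C)=CC[C@H]4[C@](C)(CO[Si](C)(C)C(C)(C)C)CCC[C@]34C)O[C@@H]2C1(OC)OC | intermediate
17 | epoxypholamin B, (4'R,5'S,6'S)-5',6'-epoxy-4'-hydroxy-5'-(13-hydroxydrim-7-en-11-yl)-2'-methylcyclohex-2'-en-1'-one | CC1=C[C@@H](O)[C@]2(C[C@H]3C(C)=CC[C@H]4[C@](C)(CO)CCC[C@]34C)O[C@@H]2C1=O | target

**Step count**
Total: 14 steps. Longest linear sequence: 12 steps (steps 1–8 and 11–14); steps 9–10 make the second fragment.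

**Three steps most likely to fail, with fallbacks**

Step 4 (bicyclisation). The CH2OTBS group inductively retards oxirane opening at C11, epoxy silyl ethers can rearrange by hydride shift, and the C8 cation can also give the exocyclic olefin. The fallback sets out from 4 and moves the ring construction into the radical manifold: titanocene(III) (Cp2TiCl2/Mn, collidine·HCl, TMSCl, THF, rt) opens the oxirane homolytically and the tertiary radical cyclises through the same chair–chair fold, terminating cleanly by Ti-assisted hydrogen loss to the exocyclic olefin 3β-hydroxy-13-(tert-butyldimethylsilyloxy)drim-8(12)-en-11-yl acetate F1. In this mode C4 rests on the larger CH2OTBS group taking the equatorial position rather than on stereospecific opening. Grieco isomerisation (RhCl3·3H2O, EtOH, 70 °C), which favours β-hydride loss from the accessible C7 over the hindered C9, then moves the double bond into the ring and the sequence comes back to the route at 5.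

Step 11 (coupling at the dienone level). Zinc insertion into the β-branched iodide may be slow, and the iodo dienone can be reduced or dehalogenated faster than the hindered alkyl group is transferred. The fallback sets out from 9 (as its zinc reagent 13) and 11: Negishi coupling of 13 with the aryl iodide 11 (phenol deprotonated beforehand with NaH; Pd(OAc)2/SPhos, THF, 50 °C) is an ordinary aryl–alkyl coupling and gives 2-[13-(tert-butyldimethylsilyloxy)drim-7-en-11-yl]-4-methoxy-5-methylphenol F2. Oxidative dearomatisation of F2 (PhI(OAc)2, MeOH, 0 °C) then comes back to the route at 14, at the cost of one extra step.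

Step 12 (facial selectivity of the epoxidation). The drimane is too remote to bias the dienone faces, so the outcome rests entirely on the phase-transfer catalyst, which has little precedent for an α-branched alkyl quinone monoketal. The fallback sets out from 14 and replaces reagent control by an auxiliary on the ketal carbon next to the reacting C6'. Transketalisation with threo-hydrobenzoin (whichever enantiomer leads to the 5'R,6'S epoxide; PPTS, benzene, 50 °C) gives the trans-4,5-diphenyl-1,3-dioxolane spiroketal of the dienone F3. Its C2-symmetric ketal differentiates the two faces at C6' in a plain Weitz–Scheffer epoxidation (t-BuOOH, DBU, CH2Cl2, 0 °C) to give the (5'R,6'S)-epoxy ketone diphenyldioxolane ketal F4. DIBAL-H reduction as in step 13 gives the (4'R,5'S,6'S)-epoxy alcohol diphenyldioxolane ketal F5, and aqueous HF in MeCN removes auxiliary and silyl group, coming back to the route at 17.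

**Further compounds**
F1 | step 4 | 3β-hydroxy-13-(tert-butyldimethylsilyloxy)drim-8(12)-en-11-yl acetate | CC(=O)OC[C@H]1C(=C)CC[C@H]2[C@](C)(CO[Si](C)(C)C(C)(C)C)[C@@H](O)CC[C@]12C
F2 | step 11 | 2-[13-(tert-butyldimethylsilyloxy)drim-7-en-11-yl]-4-methoxy-5-methylphenol | COc1cc(C[C@H]2C(C)=CC[C@H]3[C@](C)(CO[Si](C)(C)C(C)(C)C)CCC[C@]23C)c(O)cc1C
F3 | step 12 | trans-4,5-diphenyl-1,3-dioxolane spiroketal of dienone 14 (structures F3–F5 do not show the hand of the auxiliary) | CC1=CC(=O)C(C[C@H]2C(C)=CC[C@H]3[C@](C)(CO[Si](C)(C)C(C)(C)C)CCC[C@]23C)=CC14OC(c5ccccc5)C(c5ccccc5)O4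
F4 | step 12 | (5'R,6'S)-epoxy ketone trans-diphenyldioxolane ketal | CC1=CC(=O)[C@]2(C[C@H]3C(C)=CC[C@H]4[C@](C)(CO[Si](C)(C)C(C)(C)C)CCC[C@]34C)O[C@@H]2C15OC(c6ccccc6)C(c6ccccc6)O5
F5 | step 12 | (4'R,5'S,6'S)-epoxy alcohol trans-diphenyldioxolane ketal | CC1=C[C@@H](O)[C@]2(C[C@H]3C(C)=CC[C@H]4[C@](C)(CO[Si](C)(C)C(C)(C)C)CCC[C@]34C)O[C@@H]2C15OC(c6ccccc6)C(c6ccccc6)O5
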